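- In a one-step world each reagent makes one product, so dawn's charge allows X, the share of the substrates found as product, to reach 20.0%. Dawn's readings from 2.00 min on average 17.4%, and summer's average 32.1%.

in all of them: left-handed substrate 0.050 M; right-handed substrate 0.050 M

| run | reagent | catalyst | remark | time |
|---|---|---|---|---|
| dawn | 0.020 M | 1 mM | run made earlier |  |
| summer | 0.045 M | 1 mM | run made earlier |  |
| noon | 0.030 M | 0.50 mM | run made earlier |  |
| flask | 0.0300 M | 1.0 mM |  | 12 min |

| run | time / min | left-handed substrate / % | right-handed substrate / % | right-handed product / % | left-handed product / % |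
|---|---|---|---|---|---|
| dawn | 1.00 | 41.3 | 46.7 | 3.1 | 10.4 |
| dawn | 2.00 | 37.7 | 46.2 | 4.6 | 13.0 |
| dawn | 5.00 | 39.5 | 46.3 | 3.6 | 13.6 |
| dawn | 12.0 | 38.3 | 46.3 | 4.8 | 12.6 |
| summer | 3.00 | 30.1 | 41.9 | 10.5 | 21.4 |
| summer | 6.00 | 28.3 | 43.1 | 9.8 | 21.0 |
| summer | 10.0 | 27.8 | 39.8 | 8.6 | 23.4 |
| summer | 12.0 | 28.1 | 39.8 | 10.5 | 23.2 |
| noon | 3.00 | 36.8 | 44.6 | 4.0 | 13.1 |
| noon | 6.00 | 35.7 | 44.5 | 6.5 | 12.7 |
| noon | 10.0 | 36.0 | 43.4 | 6.1 | 15.5 |
| noon | 12.0 | 36.0 | 44.2 | 3.8 | 15.0 |

(readings scatter by 1 percentage point)

- the largest share of what was charged as left-handed substrate and right-handed substrate together, at 12 min belongs to (left-handed substrate / right-handed product / left-handed product / right-handed substrate)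
- the largest share itself, whichever of these holds it, in percent of the left-handed substrate and right-handed substrate together charged

- Marginal capture m, the extra product per extra reagent between dawn and summer, is 0.588, below dawn's average return of 0.870.
- Assuming the return falls steadily with catalyst held at 1.0 mM, the flask's X lies between 23.3%, on the line with slope m, and 26.1%, at dawn's average.
- Right-handed substrate is half the charge minus a correction fX, with f the right-handed product's part of X: 0.249 at dawn, 0.307 in summer. The bracket is 42.0% to 44.2%.
- The forecast, right-handed substrate at 43.6% (42.6% to 44.6%), holds that “reagent is exhausted and partly wasted”; its value lies inside the bracket.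
- The flask gives right-handed substrate at 43.1%, also inside, with 23.6% as products, 0.37 percentage points above the line with slope m.

    reagent + catalyst + left-handed substrate → catalyst + left-handed product (k = 390 /M²/s)
    reagent + catalyst + right-handed substrate → catalyst + right-handed product (k = 142 /M²/s)
    2 reagent → self-condensation product (k = 0.231 /M/s)

- In the flask, the catalysed left-handed step alone has a reagent half-life of 0.59 min at the charged concentrations, against a first half-life of 1.20 min for self-condensation alone, about twice as long. In the flask reagent, the limiting reagent, stands at 0% at 12.0 min, less of its charge than right-handed substrate's 86%.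
- For the same flask with 0.075 M of reagent, m carried past summer gives X = 49.7%, so right-handed substrate at 34.7%; the simulation of that neighbouring flask gives 35.8%.

(Readings and results are simulated with made-up constants; noise was put on by code.)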